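## The problem

Catechin 5,4'-di-O-gallate (26) is (+)-catechin, a (2R,3S) 2,3-trans-flavan-3-ol, in which the O5 phenol of ring A and the O4' phenol of ring B carry 3,4,5-trihydroxybenzoyl groups while O7, O3' and the secondary O3 are free. The skeleton is a 1,3-diarylpropane closed to ring C through O1, which joins C2 to C8a. The only stereocentres are the neighbours C2 and C3, so an oxygen already on C3 can direct a reaction at C2. The harder question is which oxygen is which: O5 and O7 are both meta to O1 on ring A, O3' and O4' form a catechol, and O3 would compete in any acylation. Five hydroxyl groups must therefore be sorted into two sets early and kept sorted. The two aryl esters do not survive carbonate, alkoxides or organometallic reagents, and the 4'-ester can migrate to a free O3', so they must come late and be followed only by a neutral deprotection. The benzylic C2–O1 bond, para to an oxygen of ring B, ionises under acid (which epimerises C2) and can be hydrogenolysed. The feature exploited here is that O1 is an aryl alkyl ether oxygen bound to the arene carbon C8a: ring C can be closed by joining a C2 alkoxide to a halogen-bearing C8a, so that no bond to C2 or C3 is made or broken.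

## Retrosynthesis

**Esters and protecting groups (26 ← 25 ← 23 + 24 ← 22).** The last cut removes nine benzyl C–O bonds from 25. Hydrogenolysis is the only global deprotection neutral enough to follow the esters, so every permanent protecting group, on the flavan and on the gallates, is benzyl. The two aryl ester bonds of 25 are cut next, giving the diphenol 23 and the acid 24. The acylation is asked to show no selectivity at all, because 23 has exactly two free hydroxyl groups and O3 is a benzyl ether. The phenols of 23 are masked in 22 as allyl ethers. Allyl is removed by zerovalent palladium without touching benzyl, and it tolerates the bases and organometallics used earlier. Silyl ethers would not survive hot carbonate, and oxidative or acidic removals would endanger the benzylic positions.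

**Ring C (22 ← 21).** The O1–C8a bond is cut, leading to the open-chain anti bromo alcohol 21. The neighbouring cut O1–C2 needs substitution or ionisation at the labile benzylic carbon. The cut C4–C4a needs an electrophilic attack whose position on ring A is decided only by relative donor strength. In the O1–C8a cut the bromine fixes the position and both stereocentres are spectators. The forward reaction must make the C2 alkoxide the only nucleophile, which the O3 benzyl ether ensures.

**C2 stereocentre (21 ← 20).** The C2–H bond is cut, giving the α-benzyloxy aryl ketone 20 with one stereocentre. The anti relationship of 21 is what chelation-controlled hydride delivery to an α-alkoxy ketone produces. Dihydroxylation of an E-1,3-diarylpropene would give the syn diol, wrong for a closure with retention, and would also attack the allyl groups.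

**Aryl–carbonyl bond (20 ← 14 + 17).** The C2–C1' bond is cut into the Weinreb amide 14 and the ring-B bromide 17, used as its Grignard reagent 18. The cut is convergent and brings ring B in with O3' and O4' already differentiated. The addition must stop at the ketone and must not enolise the α-centre, and the chelated adduct 19 secures both. Bromide 17 comes from 2-(benzyloxy)phenol 15 by para-bromination to 16 and O-allylation.

**C3 stereocentre (14 ← 13 ← 11 + 8).** The C3–C4 bond is cut between the glycolate imide 11 and the ring-A benzylic bromide 8. C3 is the one centre that needs an external source of chirality, and the auxiliary 9 supplies it in an alkylation whose facial sense is predictable. Imide 11 is the N-benzyloxyacetyl derivative of 9, and 13 is converted directly into 14.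

**Ring A (8 ← 7 ← 6 ← 5 ← 4 ← 2 ← 1).** A mixed allyl/benzyl diether of 1 would be formylated at two non-equivalent positions with no basis for selection. The oxygens are therefore differentiated only after the formyl group is in place. The symmetric dibenzyl ether 2 is formylated next to bromine to give 4. The benzyl ether ortho to the formyl group is then removed by chelation to give 5, and that oxygen, the future O5, is allylated to 6. Reduction to 7 and bromination give 8.

## Roads not taken

**Alternative 1:** The cut is C4–C4a. The aryl epoxy ether A1 already has O1 bound to C2, a terminal oxirane at C3–C4 and both gallates in place. BF3·OEt2 would activate the oxirane, and the ring-A carbon para to the benzyloxy group would attack C4 to give the protected flavan-3-ol A2.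
- Merits: the esters are installed before ring closure and O3 is released free, so A2 needs only one hydrogenolysis to reach 26. Neither stereocentre is touched in the closure.
- Weak points: a Lewis acid is placed next to the C2–O1 benzylic aryl ether, the bond most prone to ionise, so epimerisation or fragmentation at C2 competes. Regiochemistry on ring A rests on the difference between a benzyloxy and an aroyloxy donor, and the other position ortho to O1 is also activated. The ester deactivates the ring that must act as nucleophile. Two base-labile gallates must be carried through the making of A1, including an etherification at an electron-rich benzylic carbinol.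
- Comparison: after ring closure this road is shorter by two steps, a real advantage. The chosen plan sets against it a base-mediated closure in which the bromine, not donor strength, decides the position on ring A, and in which the C2–O bond is never activated.

**Alternative 2:** The cut is O1–C2. The 1,3-diarylpropan-2-ol A3 would be oxidised by Ag2O or DDQ at its 4-hydroxy-3-benzyloxybenzyl unit to the para-quinone methide A4. One of the two equivalent ring-A phenols then adds to C2 to give 7,3'-di-O-benzylcatechin A5.
- Merits: ring A of A3 is symmetric, so O5 and O7 are differentiated at no cost and the phenol that does not cyclise is exactly the one to be galloylated. Only C3 must be made beforehand, and A5 has O5 and O4' free. It is the shortest of the routes.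
- Weak points: C2 is set in the closure by induction from C3, with the trans isomer favoured but not assured. The electron-rich ring A with two free phenols is itself open to the oxidant and can attack A4 through carbon. In A5 the free O3 competes with the phenols in the acylation.
- Comparison: this road is better in step count and in its use of symmetry. The chosen plan is longer, but it fixes C2 by a chelation-controlled reduction before the ring exists, and O3 stays capped until the end.

**Alternative 3:** Both C3–C4 and O1–C2 are cut. A chiral Brønsted acid of the binaphthol phosphoric acid class would dehydrate the salicyl alcohol A6 to the ortho-quinone methide A7. A7 would add the E-enol carbonate A8 in an inverse-demand [4+2] cycloaddition to give the chroman-3-yl benzyl carbonate A9.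
- Merits: two bonds, ring C and both stereocentres arise in one step from achiral partners. The E geometry maps onto the 2,3-trans relationship, and the carbonate falls in the final hydrogenolysis, so the endgame equals that from 22.
- Weak points: enol carbonates are weak partners for ortho-quinone methides and offer the catalyst no hydrogen-bond donor, so enantiocontrol is unproven for this pair. The required regiochemistry needs A8 to react as a para-alkoxystyrene against the polarisation imposed by its enol oxygen. A7 can dimerise, A8 must be made as the pure E isomer, and A6 still needs the O5/O7 differentiation.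
- Comparison: this road would roughly halve the number of operations. The chosen plan sets against it stereocentres made by an auxiliary alkylation and a chelation-controlled reduction, both reliable on closely related substrates, and a key step that needs no stereocontrol.

Key step: step 14

Remark on the chemistry: benzyl bromide, allyl bromide, benzyloxyacetyl chloride, N,O-dimethylhydroxylamine hydrochloride and the common reagents are taken as purchased; "gallate" is read as the 3,4,5-trihydroxybenzoate ester.

## Route

Step 1
Reactants: 1 5-bromoresorcinol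
Product: 2 1,3-bis(benzyloxy)-5-bromobenzene
Conditions: BnBr, K2CO3, DMF, 60 °C
Reagents that add atoms: benzyl bromide, BrCc1ccccc1
Why: Williamson ether synthesis; both phenols of the symmetric resorcinol are alkylated, so no selectivity is required.

Step 2
Reactants: 2 1,3-bis(benzyloxy)-5-bromobenzene
Product: 4 2,4-bis(benzyloxy)-6-bromobenzaldehyde, via aryl iminium chloride 3 (not isolated)
Conditions: POCl3, DMF, 0 → 80 °C; then aq. NaOAc, rt
Reagents that add atoms: N,N-dimethylformamide, CN(C)C=O (formyl carbon); water, O (carbonyl oxygen)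
Why: Vilsmeier–Haack formylation; 3,5-dialkoxybromobenzenes react at the carbon flanked by bromine and one ether and para to the other, the site between the two ethers being more hindered, and hydrolysis of 3 releases the aldehyde.

Step 3
Reactants: 4 2,4-bis(benzyloxy)-6-bromobenzaldehyde
Product: 5 4-benzyloxy-2-bromo-6-hydroxybenzaldehyde
Conditions: MgBr2·OEt2, toluene–Et2O, 80 °C; then 1 M HCl
Reagents that add atoms: none
Why: Chelation-assisted ether cleavage: magnesium binds the formyl oxygen and the ortho ether oxygen and bromide removes only that benzyl group, which is how O5 is told from O7, since the para ether cannot chelate.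

Step 4
Reactants: 5 4-benzyloxy-2-bromo-6-hydroxybenzaldehyde
Product: 6 2-allyloxy-4-benzyloxy-6-bromobenzaldehyde
Conditions: allyl bromide, K2CO3, DMF, 50 °C
Reagents that add atoms: allyl bromide, C=CCBr
Why: Williamson ether synthesis on the ortho phenol; the allyl group marks the future O5 and is orthogonal to benzyl.

Step 5
Reactants: 6 2-allyloxy-4-benzyloxy-6-bromobenzaldehyde
Product: 7 (2-allyloxy-4-benzyloxy-6-bromophenyl)methanol
Conditions: NaBH4, THF–MeOH, 0 °C
Reagents that add atoms: none
Why: Borohydride reduction of an aryl aldehyde; the aryl bromide and both ethers are inert.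

Step 6
Reactants: 7 (2-allyloxy-4-benzyloxy-6-bromophenyl)methanol
Product: 8 1-allyloxy-5-benzyloxy-3-bromo-2-(bromomethyl)benzene
Conditions: CBr4, PPh3, CH2Cl2, 0 °C
Reagents that add atoms: carbon tetrabromide, BrC(Br)(Br)Br
Why: Appel reaction under neutral conditions, which suits an electron-rich benzylic alcohol; the bromide should be used at once.

Step 7
Reactants: 9 (R)-4-benzyl-2-oxazolidinone
Product: 11 (R)-4-benzyl-3-(2-benzyloxyacetyl)oxazolidin-2-one, via lithiated oxazolidinone 10 (not isolated)
Conditions: n-BuLi, THF, −78 °C; then BnOCH2COCl, −78 → 0 °C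
Reagents that add atoms: benzyloxyacetyl chloride, O=C(Cl)COCc1ccccc1
Why: N-acylation of the lithium salt 10 of the Evans auxiliary with an acid chloride, the standard entry to glycolate imides.

Step 8
Reactants: 11 (R)-4-benzyl-3-(2-benzyloxyacetyl)oxazolidin-2-one; 8 1-allyloxy-5-benzyloxy-3-bromo-2-(bromomethyl)benzene
Product: 13 (R)-4-benzyl-3-[(S)-3-(2-allyloxy-4-benzyloxy-6-bromophenyl)-2-benzyloxypropanoyl]oxazolidin-2-one, via sodium Z-enolate 12 (not isolated)
Conditions: NaN(SiMe3)2, THF, −78 °C; then 8, −78 → −40 °C
Reagents that add atoms: none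
Why: Evans asymmetric alkylation of a glycolate imide: the chelated Z-enolate 12 is shielded on one face by the C4 benzyl group of the auxiliary and the benzylic bromide enters from the other, giving the (S) centre that becomes C3; the enolate is used in slight excess so that the six-step bromide is consumed.

Step 9
Reactants: 13 (R)-4-benzyl-3-[(S)-3-(2-allyloxy-4-benzyloxy-6-bromophenyl)-2-benzyloxypropanoyl]oxazolidin-2-one
Product: 14 (S)-3-(2-allyloxy-4-benzyloxy-6-bromophenyl)-2-benzyloxy-N-methoxy-N-methylpropanamide
Conditions: MeONHMe·HCl, AlMe3, CH2Cl2, −20 → 0 °C; then aq. potassium sodium tartrate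
Reagents that add atoms: N,O-dimethylhydroxylamine hydrochloride, CNOC.Cl
Why: Weinreb transamidation of an N-acyloxazolidinone with the aluminium amide made from AlMe3 and the amine salt; the α-alkoxy group assists attack at the exocyclic carbonyl and the non-basic medium leaves the stereocentre unenolised.

Step 10
Reactants: 15 2-(benzyloxy)phenol
Product: 16 2-(benzyloxy)-4-bromophenol
Conditions: NBS, MeCN, 0 °C
Reagents that add atoms: N-bromosuccinimide, O=C1CCC(=O)N1Br
Why: Electrophilic aromatic bromination; the free phenol is the stronger para director, so bromine enters para to OH at the carbon that becomes C1'.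

Step 11
Reactants: 16 2-(benzyloxy)-4-bromophenol
Product: 17 1-allyloxy-2-benzyloxy-4-bromobenzene
Conditions: allyl bromide, K2CO3, acetone, reflux
Reagents that add atoms: allyl bromide, C=CCBr
Why: Williamson ether synthesis; the allyl group on the oxygen para to bromine marks the future O4'.

Step 12
Reactants: 17 1-allyloxy-2-benzyloxy-4-bromobenzene; 14 (S)-3-(2-allyloxy-4-benzyloxy-6-bromophenyl)-2-benzyloxy-N-methoxy-N-methylpropanamide
Product: 20 (S)-1-(4-allyloxy-3-benzyloxyphenyl)-3-(2-allyloxy-4-benzyloxy-6-bromophenyl)-2-benzyloxypropan-1-one, via aryl Grignard reagent 18 (not isolated), via magnesium hemiaminal chelate 19 (not isolated)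
Conditions: Mg, THF, 50 °C; then 14, THF, 0 °C; aq. NH4Cl
Reagents that add atoms: none
Why: Weinreb ketone synthesis: Grignard reagent 18 adds once to amide 14 and the chelate 19 persists until the quench, which prevents over-addition and shields the α-centre from enolisation; an aryl Grignard reagent does not exchange with the ring-A bromide at 0 °C.

Step 13
Reactants: 20 (S)-1-(4-allyloxy-3-benzyloxyphenyl)-3-(2-allyloxy-4-benzyloxy-6-bromophenyl)-2-benzyloxypropan-1-one
Product: 21 (1R,2S)-1-(4-allyloxy-3-benzyloxyphenyl)-3-(2-allyloxy-4-benzyloxy-6-bromophenyl)-2-benzyloxypropan-1-ol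
Conditions: Zn(BH4)2, Et2O, −20 °C; aq. NH4Cl
Reagents that add atoms: none
Why: Chelation-controlled (Cram-chelate) reduction: zinc bridges the carbonyl and α-benzyloxy oxygens and hydride attacks the five-membered chelate from the face opposite the arylmethyl group, giving the anti (1R) carbinol, so C3 sets C2.

Step 14
Reactants: 21 (1R,2S)-1-(4-allyloxy-3-benzyloxyphenyl)-3-(2-allyloxy-4-benzyloxy-6-bromophenyl)-2-benzyloxypropan-1-ol
Product: 22 (2R,3S)-5-allyloxy-2-(4-allyloxy-3-benzyloxyphenyl)-3,7-bis(benzyloxy)chroman
Conditions: CuI (10 mol %), 3,4,7,8-tetramethyl-1,10-phenanthroline (20 mol %), Cs2CO3, toluene, 110 °C, under argon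
Reagents that add atoms: none
Why: Intramolecular Ullmann-type C–O coupling: Cs2CO3 and the phenanthroline-bound monovalent copper turn the C1 hydroxyl of 21 into a copper alkoxide, the tethered C–Br bond adds oxidatively to give an aryl alkoxide of trivalent copper, and reductive elimination forms O1–C8a and returns monovalent copper. The closest known reaction type is the copper-catalysed intramolecular O-arylation of secondary alcohols with aryl bromides to give chromans and 2-arylchromans. Ring C, the only ring formed, closes as a six-membered ring by attack of the chain oxygen on the arene carbon, exo with respect to the C–Br bond that breaks. No stereocentre is created: only the O–H and C–Br bonds change, so the anti alcohol from steps 8 and 13 is transcribed with retention into the 2,3-trans flavan. The selectivity needed is chemoselectivity and ring size: the O3 benzyl ether leaves the C2 alkoxide as the sole nucleophile, so no dihydrobenzofuran can form, and the bromine fixes the ring-A position so that O5 and O7 cannot be exchanged. Copper is preferred to zerovalent palladium because it does not ionise the allyl aryl ethers and is less prone to oxidise the benzylic alkoxide by β-hydride elimination; carbonate in toluene leaves benzyl and allyl ethers untouched.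

Step 15
Reactants: 22 (2R,3S)-5-allyloxy-2-(4-allyloxy-3-benzyloxyphenyl)-3,7-bis(benzyloxy)chroman
Product: 23 (2R,3S)-3,7-bis(benzyloxy)-2-(3-benzyloxy-4-hydroxyphenyl)chroman-5-ol
Conditions: Pd(PPh3)4 (5 mol %), morpholine, THF, rt
Reagents that add atoms: none
Why: Tsuji–Trost-type deallylation: zerovalent palladium ionises each allyl aryl ether to a π-allyl complex and a phenoxide and morpholine traps the allyl group; benzyl ethers and the C2–O1 bond are not allylic and remain.

Step 16
Reactants: 23 (2R,3S)-3,7-bis(benzyloxy)-2-(3-benzyloxy-4-hydroxyphenyl)chroman-5-ol; 24 3,4,5-tris(benzyloxy)benzoic acid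
Product: 25 (2R,3S)-3,7-bis(benzyloxy)-2-[3-benzyloxy-4-(3,4,5-tribenzyloxybenzoyloxy)phenyl]chroman-5-yl 3,4,5-tris(benzyloxy)benzoate
Conditions: 24 (2.5 equiv), EDCI·HCl, 4-(dimethylamino)pyridine, CH2Cl2, rt
Reagents that add atoms: none
Why: Steglich esterification of the only two free hydroxyl groups, the O5 and O4' phenols; O3, O7 and O3' are benzyl ethers, so the acylation needs no selectivity between oxygens.

Step 17
Reactants: 25 (2R,3S)-3,7-bis(benzyloxy)-2-[3-benzyloxy-4-(3,4,5-tribenzyloxybenzoyloxy)phenyl]chroman-5-yl 3,4,5-tris(benzyloxy)benzoate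
Product: 26 catechin 5,4'-di-O-gallate, (2R,3S)-3,7-dihydroxy-2-[3-hydroxy-4-(3,4,5-trihydroxybenzoyloxy)phenyl]chroman-5-yl 3,4,5-trihydroxybenzoate
Conditions: H2 (1 atm), Pd(OH)2 on carbon, THF–MeOH, rt
Reagents that add atoms: none
Why: Catalytic hydrogenolysis of nine benzyl ethers under neutral conditions, under which the aryl esters should neither cleave nor migrate readily; Pd(OH)2 on carbon is the usual catalyst for perbenzylated catechin gallates, and the reaction is stopped at full debenzylation to spare the C2–O1 bond.

## Compound list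

1 | 5-bromoresorcinol | Oc1cc(O)cc(Br)c1 | starting material
2 | 1,3-bis(benzyloxy)-5-bromobenzene | Brc1cc(OCc2ccccc2)cc(OCc2ccccc2)c1 | intermediate
3 | N-[2,4-bis(benzyloxy)-6-bromobenzylidene]-N-methylmethanaminium chloride | C[N+](C)=Cc1c(Br)cc(OCc2ccccc2)cc1OCc1ccccc1.[Cl-] | intermediate
4 | 2,4-bis(benzyloxy)-6-bromobenzaldehyde | O=Cc1c(Br)cc(OCc2ccccc2)cc1OCc1ccccc1 | intermediate
5 | 4-benzyloxy-2-bromo-6-hydroxybenzaldehyde | O=Cc1c(O)cc(OCc2ccccc2)cc1Br | intermediate
6 | 2-allyloxy-4-benzyloxy-6-bromobenzaldehyde | C=CCOc1cc(OCc2ccccc2)cc(Br)c1C=O | intermediate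
7 | (2-allyloxy-4-benzyloxy-6-bromophenyl)methanol | C=CCOc1cc(OCc2ccccc2)cc(Br)c1CO | intermediate
8 | 1-allyloxy-5-benzyloxy-3-bromo-2-(bromomethyl)benzene | C=CCOc1cc(OCc2ccccc2)cc(Br)c1CBr | intermediate
9 | (R)-4-benzyl-2-oxazolidinone | O=C1N[C@H](Cc2ccccc2)CO1 | starting material
10 | lithium salt of (R)-4-benzyl-2-oxazolidinone | O=C1[N-][C@H](Cc2ccccc2)CO1.[Li+] | intermediate
11 | (R)-4-benzyl-3-(2-benzyloxyacetyl)oxazolidin-2-one | O=C(COCc1ccccc1)N1C(=O)OC[C@H]1Cc1ccccc1 | intermediate
12 | sodium (Z)-enolate of 11 | [Na+].[O-]/C(=C\OCc1ccccc1)N1C(=O)OC[C@H]1Cc1ccccc1 | intermediate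
13 | (R)-4-benzyl-3-[(S)-3-(2-allyloxy-4-benzyloxy-6-bromophenyl)-2-benzyloxypropanoyl]oxazolidin-2-one | C=CCOc1cc(OCc2ccccc2)cc(Br)c1C[C@H](OCc1ccccc1)C(=O)N1C(=O)OC[C@H]1Cc1ccccc1 | intermediate
14 | (S)-3-(2-allyloxy-4-benzyloxy-6-bromophenyl)-2-benzyloxy-N-methoxy-N-methylpropanamide | C=CCOc1cc(OCc2ccccc2)cc(Br)c1C[C@H](OCc1ccccc1)C(=O)N(C)OC | intermediate
15 | 2-(benzyloxy)phenol | Oc1ccccc1OCc1ccccc1 | starting material
16 | 2-(benzyloxy)-4-bromophenol | Oc1ccc(Br)cc1OCc1ccccc1 | intermediate
17 | 1-allyloxy-2-benzyloxy-4-bromobenzene | C=CCOc1ccc(Br)cc1OCc1ccccc1 | intermediate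
18 | (4-allyloxy-3-benzyloxyphenyl)magnesium bromide | C=CCOc1ccc([Mg]Br)cc1OCc1ccccc1 | intermediate
19 | bromomagnesium (2S)-1-(4-allyloxy-3-benzyloxyphenyl)-3-(2-allyloxy-4-benzyloxy-6-bromophenyl)-2-benzyloxy-1-[methoxy(methyl)amino]propan-1-olate | C=CCOc1ccc(C(O[Mg]Br)(N(C)OC)[C@@H](OCc2ccccc2)Cc2c(Br)cc(OCc3ccccc3)cc2OCC=C)cc1OCc1ccccc1 | intermediate
20 | (S)-1-(4-allyloxy-3-benzyloxyphenyl)-3-(2-allyloxy-4-benzyloxy-6-bromophenyl)-2-benzyloxypropan-1-one | C=CCOc1ccc(C(=O)[C@@H](OCc2ccccc2)Cc2c(Br)cc(OCc3ccccc3)cc2OCC=C)cc1OCc1ccccc1 | intermediate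
21 | (1R,2S)-1-(4-allyloxy-3-benzyloxyphenyl)-3-(2-allyloxy-4-benzyloxy-6-bromophenyl)-2-benzyloxypropan-1-ol | C=CCOc1ccc([C@@H](O)[C@@H](OCc2ccccc2)Cc2c(Br)cc(OCc3ccccc3)cc2OCC=C)cc1OCc1ccccc1 | intermediate
22 | (2R,3S)-5-allyloxy-2-(4-allyloxy-3-benzyloxyphenyl)-3,7-bis(benzyloxy)chroman | C=CCOc1ccc([C@H]2Oc3cc(OCc4ccccc4)cc(OCC=C)c3C[C@@H]2OCc2ccccc2)cc1OCc1ccccc1 | intermediate
23 | (2R,3S)-3,7-bis(benzyloxy)-2-(3-benzyloxy-4-hydroxyphenyl)chroman-5-ol | Oc1ccc([C@H]2Oc3cc(OCc4ccccc4)cc(O)c3C[C@@H]2OCc2ccccc2)cc1OCc1ccccc1 | intermediate
24 | 3,4,5-tris(benzyloxy)benzoic acid | O=C(O)c1cc(OCc2ccccc2)c(OCc2ccccc2)c(OCc2ccccc2)c1 | starting material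
25 | (2R,3S)-3,7-bis(benzyloxy)-2-[3-benzyloxy-4-(3,4,5-tribenzyloxybenzoyloxy)phenyl]chroman-5-yl 3,4,5-tris(benzyloxy)benzoate | O=C(Oc1ccc([C@H]2Oc3cc(OCc4ccccc4)cc(OC(=O)c4cc(OCc5ccccc5)c(OCc5ccccc5)c(OCc5ccccc5)c4)c3C[C@@H]2OCc2ccccc2)cc1OCc1ccccc1)c1cc(OCc2ccccc2)c(OCc2ccccc2)c(OCc2ccccc2)c1 | intermediate
26 | catechin 5,4'-di-O-gallate | O=C(Oc1ccc([C@H]2Oc3cc(O)cc(OC(=O)c4cc(O)c(O)c(O)c4)c3C[C@@H]2O)cc1O)c1cc(O)c(O)c(O)c1 | target

## Step count and risks

Total: 17 steps. Longest linear sequence: 14 steps (steps 1–6, 8, 9, 12–17).

**Step 14 (key step).** The most likely failure is slow coupling of the ortho-substituted aryl bromide with a hindered secondary benzylic alkoxide, with reductive loss of bromine or oxidation of the carbinol back to ketone 20 competing at 110 °C. The fallback closes ring C at O1–C2 by Mitsunobu inversion and sets out from ketone 20.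
- Reduction of 20 under Felkin–Anh control with LiBH(s-Bu)3 in THF at −78 °C should give the syn alcohol (1S,2S)-1-(4-allyloxy-3-benzyloxyphenyl)-3-(2-allyloxy-4-benzyloxy-6-bromophenyl)-2-benzyloxypropan-1-ol F1.
- Bromine–lithium exchange with n-BuLi (2.2 equiv, −78 °C) and trapping with 2-isopropoxy-4,4,5,5-tetramethyl-1,3,2-dioxaborolane should give the arylboronic ester (1S,2S)-1-(4-allyloxy-3-benzyloxyphenyl)-3-[2-allyloxy-4-benzyloxy-6-(4,4,5,5-tetramethyl-1,3,2-dioxaborolan-2-yl)phenyl]-2-benzyloxypropan-1-ol F2.
- Oxidation with H2O2 and NaOH should give the phenol 3-allyloxy-2-[(2S,3S)-3-(4-allyloxy-3-benzyloxyphenyl)-2-benzyloxy-3-hydroxypropyl]-5-benzyloxyphenol F3.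
- Treatment of F3 with PPh3 and diisopropyl azodicarboxylate closes ring C with inversion at the carbinol carbon and rejoins the route at compound 22.

**Step 8.** The 2,4-dialkoxybenzylic bromide 8 may ionise and self-condense before the glycolate enolate, which decomposes above about −40 °C, has alkylated, so conversion may be poor. The fallback replaces alkylation by aldol addition and deoxygenation and sets out from aldehyde 6.
- The enantiomeric imide (S)-4-benzyl-3-(2-benzyloxyacetyl)oxazolidin-2-one F4 is prepared from the (S)-auxiliary as in step 7.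
- Its boron enolate (Bu2BOTf, i-Pr2NEt, CH2Cl2, −78 → 0 °C) should add to 6 through a Zimmerman–Traxler transition state to give the syn aldol (S)-4-benzyl-3-[(2S,3R)-3-(2-allyloxy-4-benzyloxy-6-bromophenyl)-2-benzyloxy-3-hydroxypropanoyl]oxazolidin-2-one F5. The unchelated boron enolate reacts on the face opposite to that of the chelated sodium enolate, which is why the other auxiliary gives the same C3 configuration.
- Ionic deoxygenation of the electron-rich benzylic hydroxyl with Et3SiH and CF3CO2H should give (S)-4-benzyl-3-[(S)-3-(2-allyloxy-4-benzyloxy-6-bromophenyl)-2-benzyloxypropanoyl]oxazolidin-2-one F6.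
- Transamidation of F6 as in step 9 rejoins the route at compound 14.

**Step 12.** Addition to the hindered amide may be incomplete, and the α-proton of aryl ketone 20 is acidic enough for partial epimerisation of C3 during quench and purification. The fallback goes through the aldehyde and sets out from amide 14.
- Reduction with i-Bu2AlH in THF at −78 °C should give (S)-3-(2-allyloxy-4-benzyloxy-6-bromophenyl)-2-benzyloxypropanal F7.
- Addition of Grignard reagent 18 at −78 °C should give the carbinols as a mixture of 21 and its C1 epimer F1.
- Oxidation of the mixture with Dess–Martin periodinane buffered with NaHCO3 rejoins the route at compound 20 without exposure to base.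

**Step 13.** Facial selectivity may be eroded if zinc chelation is incomplete for the conjugated, electron-rich aryl ketone, which would contaminate 21 with the syn carbinol and, after step 14, give the 2,3-cis flavan. The fallback replaces substrate control by catalyst control and sets out from 20. Corey–Bakshi–Shibata reduction with (R)-1-butyl-3,3-diphenyltetrahydro-1H,3H-pyrrolo[1,2-c][1,3,2]oxazaborole and catecholborane in toluene at −78 °C should give 21 directly. The (R)-catalyst is chosen on the usual model with the aryl group as the larger ketone substituent, and catecholborane is used because it does not hydroborate the allyl ethers.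

**Step 17.** Over-reduction by hydrogenolysis of the benzylic C2–O1 bond, slow cleavage of the aliphatic O3 benzyl ether, or migration of the 4'-acyl group to the freed O3' during a long reaction are the likely problems. The fallback is non-reductive and sets out from 25. BCl3 with pentamethylbenzene as cation scavenger in CH2Cl2 at −78 °C cleaves aryl and alkyl benzyl ethers quickly and spares aryl esters, and should give 26 directly.

## Further compounds

F1 | step 14 | (1S,2S)-1-(4-allyloxy-3-benzyloxyphenyl)-3-(2-allyloxy-4-benzyloxy-6-bromophenyl)-2-benzyloxypropan-1-ol | C=CCOc1ccc([C@H](O)[C@@H](OCc2ccccc2)Cc2c(Br)cc(OCc3ccccc3)cc2OCC=C)cc1OCc1ccccc1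
F2 | step 14 | (1S,2S)-1-(4-allyloxy-3-benzyloxyphenyl)-3-[2-allyloxy-4-benzyloxy-6-(4,4,5,5-tetramethyl-1,3,2-dioxaborolan-2-yl)phenyl]-2-benzyloxypropan-1-ol | C=CCOc1ccc([C@H](O)[C@@H](OCc2ccccc2)Cc2c(B3OC(C)(C)C(C)(C)O3)cc(OCc3ccccc3)cc2OCC=C)cc1OCc1ccccc1
F3 | step 14 | 3-allyloxy-2-[(2S,3S)-3-(4-allyloxy-3-benzyloxyphenyl)-2-benzyloxy-3-hydroxypropyl]-5-benzyloxyphenol | C=CCOc1ccc([C@H](O)[C@@H](OCc2ccccc2)Cc2c(O)cc(OCc3ccccc3)cc2OCC=C)cc1OCc1ccccc1
F4 | step 8 | (S)-4-benzyl-3-(2-benzyloxyacetyl)oxazolidin-2-one | O=C(COCc1ccccc1)N1C(=O)OC[C@@H]1Cc1ccccc1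
F5 | step 8 | (S)-4-benzyl-3-[(2S,3R)-3-(2-allyloxy-4-benzyloxy-6-bromophenyl)-2-benzyloxy-3-hydroxypropanoyl]oxazolidin-2-one | C=CCOc1cc(OCc2ccccc2)cc(Br)c1[C@@H](O)[C@H](OCc1ccccc1)C(=O)N1C(=O)OC[C@@H]1Cc1ccccc1
F6 | step 8 | (S)-4-benzyl-3-[(S)-3-(2-allyloxy-4-benzyloxy-6-bromophenyl)-2-benzyloxypropanoyl]oxazolidin-2-one | C=CCOc1cc(OCc2ccccc2)cc(Br)c1C[C@H](OCc1ccccc1)C(=O)N1C(=O)OC[C@@H]1Cc1ccccc1
F7 | step 12 | (S)-3-(2-allyloxy-4-benzyloxy-6-bromophenyl)-2-benzyloxypropanal | C=CCOc1cc(OCc2ccccc2)cc(Br)c1C[C@H](OCc1ccccc1)C=O
F0 | step 13 | none | none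
F0 | step 17 | none | none
A1 | alternative 1 | 2-benzyloxy-4-[(R)-[3-benzyloxy-5-(3,4,5-tribenzyloxybenzoyloxy)phenoxy][(S)-oxiran-2-yl]methyl]phenyl 3,4,5-tris(benzyloxy)benzoate | O=C(Oc1ccc([C@@H](Oc2cc(OCc3ccccc3)cc(OC(=O)c3cc(OCc4ccccc4)c(OCc4ccccc4)c(OCc4ccccc4)c3)c2)[C@@H]2CO2)cc1OCc1ccccc1)c1cc(OCc2ccccc2)c(OCc2ccccc2)c(OCc2ccccc2)c1
A2 | alternative 1 | 7,3'-di-O-benzyl-(+)-catechin 5,4'-bis(3,4,5-tri-O-benzylgallate) | O=C(Oc1ccc([C@H]2Oc3cc(OCc4ccccc4)cc(OC(=O)c4cc(OCc5ccccc5)c(OCc5ccccc5)c(OCc5ccccc5)c4)c3C[C@@H]2O)cc1OCc1ccccc1)c1cc(OCc2ccccc2)c(OCc2ccccc2)c(OCc2ccccc2)c1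
A3 | alternative 2 | (R)-1-(3-benzyloxy-4-hydroxyphenyl)-3-(4-benzyloxy-2,6-dihydroxyphenyl)propan-2-ol | Oc1ccc(C[C@@H](O)Cc2c(O)cc(OCc3ccccc3)cc2O)cc1OCc1ccccc1
A4 | alternative 2 | 2-benzyloxy-4-[(S)-3-(4-benzyloxy-2,6-dihydroxyphenyl)-2-hydroxypropylidene]cyclohexa-2,5-dien-1-one | O=C1C=CC(=C[C@@H](O)Cc2c(O)cc(OCc3ccccc3)cc2O)C=C1OCc1ccccc1
A5 | alternative 2 | 7,3'-di-O-benzyl-(+)-catechin | Oc1ccc([C@H]2Oc3cc(OCc4ccccc4)cc(O)c3C[C@@H]2O)cc1OCc1ccccc1
A6 | alternative 3 | 3-allyloxy-5-benzyloxy-2-(hydroxymethyl)phenol | OCc1c(O)cc(OCc2ccccc2)cc1OCC=C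
A7 | alternative 3 | 5-allyloxy-3-benzyloxy-6-methylidenecyclohexa-2,4-dien-1-one | C=C1C(=O)C=C(OCc2ccccc2)C=C1OCC=C
A8 | alternative 3 | benzyl (E)-2-(4-allyloxy-3-benzyloxyphenyl)ethenyl carbonate | C=CCOc1ccc(/C=C/OC(=O)OCc2ccccc2)cc1OCc1ccccc1
A9 | alternative 3 | benzyl (2R,3S)-5-allyloxy-2-(4-allyloxy-3-benzyloxyphenyl)-7-benzyloxychroman-3-yl carbonate | C=CCOc1ccc([C@H]2Oc3cc(OCc4ccccc4)cc(OCC=C)c3C[C@@H]2OC(=O)OCc2ccccc2)cc1OCc1ccccc1
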